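## Structural features

The target is 5-[(2R)-2-hydroxyheptadecyl]benzene-1,3-diol: one benzene ring with hydroxyl groups at C1 and C3 (a resorcinol) and an unbranched seventeen-carbon chain at C5. The chain is joined to the ring through a benzylic methylene (C-alpha); the next carbon (C-beta) is a secondary carbinol, and a straight pentadecyl group begins at C-gamma. C-beta, R-configured, is the only stereocentre, so no neighbouring centre can be mismatched or epimerised, but nothing in the molecule can steer its formation either. The fragile sites are the electron-rich resorcinol (easily oxidised as its phenoxide, and acidic enough to quench organometallic reagents) and the homobenzylic alcohol, which strong acid can dehydrate towards a conjugated styrene. The real difficulty is that C-beta lies between two methylene groups of almost equal size, ArCH2 and alkyl-CH2, so ketone reduction or resolution discriminates poorly; the centre is best created while a C–C bond is formed. The key step treats C-alpha and C-beta as the two carbons of a vinyl group on boron: the terminal carbon receives the ring (as its dimethyl ether), and the boron-bearing carbon receives the pentadecyl chain by a 1,2-shift and keeps boron as a stand-in for the hydroxyl oxygen.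

## Logic of the disconnections

9 ⇒ 8. Going backwards, the two phenolic hydrogens are exchanged for methyl groups, so the bonds cut in the forward step are the two aryl O–CH3 bonds. The mask is needed because free phenols would destroy 4 and 6, and methyl ethers are the smallest group that survives organolithium, palladium and alkaline peroxide. The gain is that the arene becomes the cheap commodity 1. The demand is an exhaustive O-demethylation of 8 that leaves the carbinol and its configuration alone, which calls for a Lewis acid at low temperature and not for a thiolate, which tends to stall after the first cleavage.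

8 ⇒ 7. The C-beta–O bond is traced back to a C-beta–B bond. Boron is what the key step leaves on C-beta, and its replacement by oxygen is stereospecific. The gain is that the stereochemical problem moves from a C–O to a C–C bond-forming event. The demand is an oxidation with full retention that does not touch the electron-rich ring.

7 ⇒ 2 + 6. Two skeletal bonds are cut, aryl–C-alpha and C-beta–C-gamma. They flank the two-carbon linchpin, so cutting both dissects 7 into an aryl electrophile, a two-carbon boron unit and a C15 nucleophile, all achiral. The gain is that the whole carbon skeleton of 9 and its only stereocentre arise in one operation. The demand is threefold: a chiral catalyst must select one face of the vinyl group of 6, the 1,2-shift must outrun direct transfer of a group from boron to the metal, and the medium must be kept free of coordinating halide.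

6 ⇒ 4 + 5. The B–C bond to the pentadecyl group is cut. Ate-complex formation is a plain addition of a carbanion to tricoordinate boron, and 5 is bought. The demand is strictly equal amounts of 4 and 5, since surplus 4 would later attack 2 at sulfur.

4 ⇒ 3. The C–Li bond is traced back to C–Br, because 3 is the commercial C15 electrophile. Direct reductive metalation is preferred to halogen–metal exchange with a tertiary alkyllithium, which is sluggish and partly radical at a primary bromide and needs a pyrophoric reagent. The demand is low temperature to restrain Wurtz coupling, and removal of the halide salt formed beside 4 before the catalyst is added.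

2 ⇒ 1. The S–O bond of the sulfonate is cut. The triflate is chosen over a halide because its counter-ion does not bind palladium. The demand is only a routine sulfonylation.

## Other disconnections considered

Alternative 1: The cut is the ring bond between the chain-bearing ring carbon and the neighbouring ester-bearing carbon. The open-chain precursor is methyl (9R)-9-(tert-butyldimethylsilyloxy)-3,5,7-trioxotetracosanoate A1. In the forward key step, mild aqueous base would make C2 attack the C7 ketone; dehydration and enolisation would then give methyl 2,4-dihydroxy-6-[(2R)-2-(tert-butyldimethylsilyloxy)heptadecyl]benzoate A2.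
- In favour: the arene is born with both phenols free, the substitution pattern follows from the chain, and ring formation needs no metal or chiral ligand.
- Against: the step does not create C-beta, so the centre must be imported. In A1 the silyloxy group is beta to the C7 ketone, so base-induced elimination competes with the aldol and would erase the centre. A1 is laborious to assemble and can close to pyrones or by Claisen-type modes. After A2, ester hydrolysis, decarboxylation and desilylation are still needed to reach 9.
- Comparison: on structure it builds a ring that can be bought, while the chosen plan spends its key step on the stereocentre. On mechanism, aromatisation-driven closure is in principle as dependable as the metallate shift, so the two are equal there. On the end game it is the better plan, because no aryl ether has to be cleaved. On step economy it is clearly worse, roughly twice as long.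

Alternative 2: Here the carbon skeleton is made first as (E)-1-(3,5-dimethoxyphenyl)heptadec-1-ene A3, and the two C–O bonds at C-alpha and C-beta are formed by a dioxirane generated from a fructose-derived chiral ketone. The product is (2R,3R)-2-(3,5-dimethoxyphenyl)-3-pentadecyloxirane A4; hydrogenolysis of its benzylic C-alpha–O bond would give 8.
- In favour: face selection for E-disubstituted styrenyl alkenes is predictable, the catalyst is cheap and metal-free, no pyrophoric reagent is needed, and the hydrogenolysis leaves C-beta untouched.
- Against: A3 must be made geometrically pure in one or two extra steps, since any Z isomer lowers the optical purity. A centre at C-alpha is created only to be destroyed. The electron-rich aryl epoxide A4 can rearrange to a ketone if the pH drifts. The same demethylation still follows.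
- Comparison: both plans rely on catalyst-controlled face selection of a pi bond. The alternative is the equal of the chosen plan in step count (about five) and in predictability of the stereochemical outcome, and the better one in operational simplicity. The chosen plan is more convergent, forming both C–C bonds and the centre from three achiral pieces in one flask without redox detours.

Alternative 3: Three ring bonds are cut (C1–C2, C3–C4 and C1–C6 of the phenol). Heating 3-[(2R)-2-(tert-butyldimethylsilyloxy)heptadecyl]cyclobut-2-en-1-one A5 with ethoxyethyne A6 would open A5 to a vinylketene. A [2+2] addition, a four-electron ring opening and a six-electron electrocyclisation would then give 3-ethoxy-5-[(2R)-2-(tert-butyldimethylsilyloxy)heptadecyl]phenol A7.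
- In favour: the ring synthesis is regiospecific and metal-free, and it delivers one phenol already free.
- Against: A5 needs a multistep synthesis with the stereocentre already installed by other means. The cascade needs prolonged heating of sensitive partners. An ethyl ether and a silyl ether must still be removed to reach 9.
- Comparison: on bonds formed per operation the cascade is the equal of the chosen key step (three ring bonds against two skeletal bonds and a stereocentre). On protecting-group load it is the better plan, with one O-alkyl group to cleave instead of two. It leaves the only real problem of the target, C-beta, unsolved, and it is several steps longer.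

Key step: step 3

Assumption: the (Rp,Rp) antipode of the MandyPhos ligand C52H50FeN2P2 is taken as the one that leads to the R boronate when an alkyl group migrates; if a small test run indicates the opposite sense, the (Sp,Sp) antipode is used and nothing else changes.

## Route

Step 1
Reactants: 1 3,5-dimethoxyphenol
Product: 2 3,5-dimethoxyphenyl trifluoromethanesulfonate
Conditions: Tf2O (1.1 equiv), pyridine (2 equiv), CH2Cl2, 0 °C to rt
Reagents that add atoms: trifluoromethanesulfonic anhydride, O=S(=O)(OS(=O)(=O)C(F)(F)F)C(F)(F)F
Why: O-sulfonylation of a phenol with triflic anhydride under pyridine; the phenol oxygen attacks sulfur, the meta-methoxy groups are spectators, and the aryl triflate should be stable to chromatography.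

Step 2
Reactants: 3 1-bromopentadecane
Product: 4 pentadecyllithium (ether solution, titrated and used at once)
Conditions: Li granules (0.5% Na, 2.5 equiv), Et2O, −10 °C, argon; decanted from excess Li
Reagents that add atoms: lithium metal, [Li]
Why: Direct reductive lithiation of a primary alkyl bromide in ether is the classical preparation of long-chain n-alkyllithiums; low temperature and slow addition should hold back Wurtz coupling, and no pyrophoric tertiary alkyllithium is needed. The LiBr formed stays in solution and is removed in step 3.

Step 3
Reactants: 4 pentadecyllithium; 5 vinylboronic acid pinacol ester (4,4,5,5-tetramethyl-2-vinyl-1,3,2-dioxaborolane); 2 3,5-dimethoxyphenyl trifluoromethanesulfonate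
Product: 7 2-[(2R)-1-(3,5-dimethoxyphenyl)heptadecan-2-yl]-4,4,5,5-tetramethyl-1,3,2-dioxaborolane, via lithium pentadecyl(vinyl)pinacolatoborate 6 (not isolated)
Conditions: 5 (1.05 equiv), Et2O, 0 °C to rt; volatiles removed; degassed THF, NaOTf (2 equiv), Pd(OAc)2 (2 mol%), (Rp,Rp)-MandyPhos C52H50FeN2P2 (2.4 mol%), 2 (1.1 equiv), 60 °C, 16 h
Reagents that add atoms: none
Why: Addition of 4 to the vacant orbital on boron of 5 gives the tetracoordinate vinylborate 6, and NaOTf then removes the bromide carried over from step 2 as insoluble NaBr. Pd(OAc)2 is reduced in the flask to zerovalent palladium, which inserts into the C–O bond of 2 to give a cationic aryl complex of divalent palladium with a weakly bound triflate. This electrophilic centre binds the vinyl group of 6 and induces an anti 1,2-shift of the pentadecyl group from boron to the boron-bearing carbon (C-beta to C-gamma bond) while the terminal carbon bonds to palladium; reductive elimination then forms the aryl to C-alpha bond and returns zerovalent palladium. The closest known reaction type is the palladium-catalysed enantioselective conjunctive cross-coupling of vinylboron ate complexes with aryl triflates, for which primary alkyl groups are competent migrating groups. No ring is closed. The single new stereocentre at C-beta is set under catalyst control: the chiral bisphosphine leaves only one face of the bound vinyl group open to the migrating group, and the ligand antipode is chosen for R. The step needs the metallate shift to win over direct transmetalation and over beta-hydride elimination, which is secured by the non-coordinating triflate, the halide scavenger, the one-to-one ratio of 4 to 5 (no free organolithium to attack 2 at sulfur) and the fast reductive elimination imposed by the wide-bite-angle ligand.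

Step 4
Reactants: 7 2-[(2R)-1-(3,5-dimethoxyphenyl)heptadecan-2-yl]-4,4,5,5-tetramethyl-1,3,2-dioxaborolane
Product: 8 (2R)-1-(3,5-dimethoxyphenyl)heptadecan-2-ol
Conditions: 30% aq H2O2, 3 M aq NaOH, THF, 0 °C to rt; then aq Na2S2O3
Reagents that add atoms: hydrogen peroxide, OO
Why: Alkaline peroxide oxidation of a secondary alkylboronic ester: hydroperoxide adds to boron and the alkyl group migrates from boron to oxygen with retention, so C-beta keeps its configuration. The descriptor stays R because O, ArCH2, alkyl rank in the same cyclic sense as ArCH2, alkyl, B; the aryl methyl ethers are inert.

Step 5
Reactants: 8 (2R)-1-(3,5-dimethoxyphenyl)heptadecan-2-ol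
Product: 9 5-[(2R)-2-hydroxyheptadecyl]benzene-1,3-diol (CNP0283129.1)
Conditions: BBr3 (1 M in CH2Cl2, 4.5 equiv), CH2Cl2, −78 °C to 0 °C; then ice water, aq NaHCO3, under argon
Reagents that add atoms: none
Why: Lewis-acid cleavage of aryl methyl ethers: BBr3 binds each methoxy oxygen and bromide removes the methyl group by SN2, giving neutral aryloxyboranes, so the second ether should cleave as readily as the first. The carbinol is held as its bromoborane ester, which an unactivated secondary carbon should not ionise at or below 0 °C, and is returned on hydrolysis with C-beta untouched; free secondary alcohols are routinely carried through this reagent.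

## Compound list

1 | 3,5-dimethoxyphenol | COc1cc(O)cc(OC)c1 | starting material
2 | 3,5-dimethoxyphenyl trifluoromethanesulfonate | COc1cc(OC)cc(OS(=O)(=O)C(F)(F)F)c1 | intermediate
3 | 1-bromopentadecane | CCCCCCCCCCCCCCCBr | starting material
4 | pentadecyllithium | [Li]CCCCCCCCCCCCCCC | intermediate
5 | vinylboronic acid pinacol ester (4,4,5,5-tetramethyl-2-vinyl-1,3,2-dioxaborolane) | C=CB1OC(C)(C)C(C)(C)O1 | starting material
6 | lithium pentadecyl(vinyl)pinacolatoborate | [Li+].C=C[B-]1(CCCCCCCCCCCCCCC)OC(C)(C)C(C)(C)O1 | intermediate (not isolated)
7 | 2-[(2R)-1-(3,5-dimethoxyphenyl)heptadecan-2-yl]-4,4,5,5-tetramethyl-1,3,2-dioxaborolane | CCCCCCCCCCCCCCC[C@@H](B1OC(C)(C)C(C)(C)O1)Cc1cc(OC)cc(OC)c1 | intermediate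
8 | (2R)-1-(3,5-dimethoxyphenyl)heptadecan-2-ol | CCCCCCCCCCCCCCC[C@@H](O)Cc1cc(OC)cc(OC)c1 | intermediate
9 | 5-[(2R)-2-hydroxyheptadecyl]benzene-1,3-diol | CCCCCCCCCCCCCCC[C@@H](O)Cc1cc(O)cc(O)c1 | target

## Step count and least certain steps

Total step count: 5. Longest linear sequence: 4 steps (steps 2, 3, 4, 5 from 3; equally steps 1, 3, 4, 5 from 1).

Step 3 (key step). The most likely failure is incomplete removal of the bromide carried over from step 2. Bromide would bind the cationic aryl palladium intermediate, stall the metallate shift and let direct transmetalation take over. A second concern is weak enantioface discrimination with a long, flexible migrating group. The fallback sets out from 4 and returns at 7, and replaces catalytic control by a stoichiometric, reagent-controlled 1,2-metallate shift (lithiation–borylation). Compound 4 is quenched with 2-isopropoxy-4,4,5,5-tetramethyl-1,3,2-dioxaborolane to give 4,4,5,5-tetramethyl-2-pentadecyl-1,3,2-dioxaborolane F1, which is purified by chromatography. Commercial 2-(3,5-dimethoxyphenyl)ethanol is acylated with N,N-diisopropylcarbamoyl chloride (Et3N, toluene, reflux) to give 2-(3,5-dimethoxyphenyl)ethyl N,N-diisopropylcarbamate F2. Carbamate-directed deprotonation alpha to oxygen with s-BuLi and (+)-sparteine in Et2O at −78 °C (removal of the pro-R hydrogen) should give [(1R)-1-lithio-2-(3,5-dimethoxyphenyl)ethyl] N,N-diisopropylcarbamate F3. F3 adds to F1 with retention to give lithium [(1R)-1-(N,N-diisopropylcarbamoyloxy)-2-(3,5-dimethoxyphenyl)ethyl](pentadecyl)pinacolatoborate F4. With MgBr2·OEt2 in refluxing Et2O the pentadecyl group migrates from boron to carbon with inversion and expels the carbamate, giving 7.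

Step 2. The most likely failure is Wurtz-type homocoupling at the metal surface together with slow initiation on a waxy bromide. This would lower and blur the titre, so that step 3 runs with surplus organolithium or surplus 5; the LiBr formed here is also the source of the halide problem in step 3. The fallback sets out from 3 and returns at 6, with the roles of the two boron partners inverted. Compound 3 is converted with Mg turnings in THF into pentadecylmagnesium bromide F5, which is trapped with 2-isopropoxy-4,4,5,5-tetramethyl-1,3,2-dioxaborolane to give the boronic ester F1 described above, freed of all halide by chromatography. Halide-free vinyllithium F6, made from Sn(CH=CH2)4 and n-BuLi, is added to F1 in Et2O at −78 °C to give 6. The coupling of step 3 then runs as written but without NaOTf.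

Step 5. The most likely failures are substitution of the secondary hydroxyl by bromide through its bromoborane ester, or acid-induced dehydration towards the styrene, if the mixture warms. Incomplete cleavage of the second ether is possible if it is kept too cold, and the free resorcinol can oxidise in air during basic work-up. The fallback sets out from 6 and returns at 9, changing the phenol mask to benzyl so that no Lewis acid is needed. Commercial 3,5-bis(benzyloxy)phenol is converted with Tf2O and pyridine into 3,5-bis(benzyloxy)phenyl trifluoromethanesulfonate F7. Coupling of F7 with 6 under the conditions of step 3 should give 2-[(2R)-1-[3,5-bis(benzyloxy)phenyl]heptadecan-2-yl]-4,4,5,5-tetramethyl-1,3,2-dioxaborolane F8. Oxidation as in step 4 gives (2R)-1-[3,5-bis(benzyloxy)phenyl]heptadecan-2-ol F9. Hydrogenolysis (H2, 1 atm, Pd/C, EtOAc–EtOH, rt) then removes both benzyl groups under neutral conditions and gives 9.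

## Further compounds

F1 | step 3 | 4,4,5,5-tetramethyl-2-pentadecyl-1,3,2-dioxaborolane | CCCCCCCCCCCCCCCB1OC(C)(C)C(C)(C)O1
F2 | step 3 | 2-(3,5-dimethoxyphenyl)ethyl N,N-diisopropylcarbamate | COc1cc(OC)cc(CCOC(=O)N(C(C)C)C(C)C)c1
F3 | step 3 | [(1R)-1-lithio-2-(3,5-dimethoxyphenyl)ethyl] N,N-diisopropylcarbamate | [Li][C@@H](OC(=O)N(C(C)C)C(C)C)Cc1cc(OC)cc(OC)c1
F4 | step 3 | lithium [(1R)-1-(N,N-diisopropylcarbamoyloxy)-2-(3,5-dimethoxyphenyl)ethyl](pentadecyl)pinacolatoborate | [Li+].CCCCCCCCCCCCCCC[B-]1(OC(C)(C)C(C)(C)O1)[C@@H](OC(=O)N(C(C)C)C(C)C)Cc1cc(OC)cc(OC)c1
F5 | step 2 | pentadecylmagnesium bromide | CCCCCCCCCCCCCCC[Mg]Br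
F6 | step 2 | vinyllithium | [Li]C=C
F7 | step 5 | 3,5-bis(benzyloxy)phenyl trifluoromethanesulfonate | O=S(=O)(Oc1cc(OCc2ccccc2)cc(OCc2ccccc2)c1)C(F)(F)F
F8 | step 5 | 2-[(2R)-1-[3,5-bis(benzyloxy)phenyl]heptadecan-2-yl]-4,4,5,5-tetramethyl-1,3,2-dioxaborolane | CCCCCCCCCCCCCCC[C@@H](B1OC(C)(C)C(C)(C)O1)Cc1cc(OCc2ccccc2)cc(OCc2ccccc2)c1
F9 | step 5 | (2R)-1-[3,5-bis(benzyloxy)phenyl]heptadecan-2-ol | CCCCCCCCCCCCCCC[C@@H](O)Cc1cc(OCc2ccccc2)cc(OCc2ccccc2)c1
A1 | alternative 1 | methyl (9R)-9-(tert-butyldimethylsilyloxy)-3,5,7-trioxotetracosanoate | CCCCCCCCCCCCCCC[C@@H](O[Si](C)(C)C(C)(C)C)CC(=O)CC(=O)CC(=O)CC(=O)OC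
A2 | alternative 1 | methyl 2,4-dihydroxy-6-[(2R)-2-(tert-butyldimethylsilyloxy)heptadecyl]benzoate | CCCCCCCCCCCCCCC[C@@H](O[Si](C)(C)C(C)(C)C)Cc1cc(O)cc(O)c1C(=O)OC
A3 | alternative 2 | (E)-1-(3,5-dimethoxyphenyl)heptadec-1-ene | CCCCCCCCCCCCCCC/C=C/c1cc(OC)cc(OC)c1
A4 | alternative 2 | (2R,3R)-2-(3,5-dimethoxyphenyl)-3-pentadecyloxirane | CCCCCCCCCCCCCCC[C@H]1O[C@@H]1c1cc(OC)cc(OC)c1
A5 | alternative 3 | 3-[(2R)-2-(tert-butyldimethylsilyloxy)heptadecyl]cyclobut-2-en-1-one | CCCCCCCCCCCCCCC[C@@H](O[Si](C)(C)C(C)(C)C)CC1=CC(=O)C1
A6 | alternative 3 | ethoxyethyne | CCOC#C
A7 | alternative 3 | 3-ethoxy-5-[(2R)-2-(tert-butyldimethylsilyloxy)heptadecyl]phenol | CCCCCCCCCCCCCCC[C@@H](O[Si](C)(C)C(C)(C)C)Cc1cc(O)cc(OCC)c1
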